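## Retrosynthetic overview

- Glaucolide K ⇐ C8–O bond: last-step allylic C–H methacryloxylation at C8 of the 1α,13-diacetoxy 7(11)-butenolide (sets C8).
- ⇐ C13–O bond: allylic bromination with transposition of an α-methylene lactone, then acetate displacement (moves the unsaturation to C7=C11).
- ⇐ C1–O bond: hydroboration–oxidation of the 1(10)-alkene (sets C10 and C1β), then Mitsunobu inversion to the 1α-acetate; the α-methylene lactone is masked as a selenol adduct during hydroboration.
- The carbon skeleton, the ten-membered ring, the oxirane and the γ-lactone (with C4, C5, C6) come unchanged from (−)-parthenolide. No ring is formed in the route; every new skeletal bond is C–O.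

Assumption: (−)-parthenolide (1), a feverfew/Magnolia isolate sold in bulk, is taken as a cheap commercial starting material; the target is (1S,4R,5R,6S,8S,10S) as read from the SMILES.

## Route

Step 1
Reactants: 1 (−)-parthenolide
Product: 2 (11S)-13-(phenylselanyl)-11βH,13-dihydroparthenolide
Conditions: PhSeH (1.1 equiv), Et3N (0.1 equiv), CH2Cl2, 0 °C
Reagents that add atoms: benzeneselenol, [SeH]c1ccccc1
Why: Seleno-Michael (conjugate) addition of the soft selenol to the α-methylene lactone masks the only other borane-reactive alkene; the C11 centre (enolate protonation on the β-face) is temporary and is erased in step 2.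

Step 2
Reactants: 2 (11S)-13-(phenylselanyl)-11βH,13-dihydroparthenolide
Product: 5 (1R,10S)-1β-hydroxy-1,10-dihydroparthenolide, via C1-alkylborane 3 (not isolated), via selenoxide 4 (not isolated)
Conditions: BH3·THF (1.5 equiv), THF, 0 °C; then NaBO3·4H2O, THF/H2O, 0 °C to rt
Reagents that add atoms: borane (as BH3·THF), B; sodium perborate (as NaBO3·4H2O), [Na+].[O-]OB=O
Why: Hydroboration–oxidation (anti-Markovnikov syn addition): borane attacks the strained E-1(10)-alkene from its exposed outer face (the face peracids use to give the 1β,10α-epoxide), putting boron on C1 (β) and hydrogen on C10 (α), which sets C10 (S) and C1 (R); perborate oxidises C–B with retention and the selenide to the selenoxide, whose syn-elimination restores the α-methylene lactone.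

Step 3
Reactants: 5 (1R,10S)-1β-hydroxy-1,10-dihydroparthenolide
Product: 6 (1S,10S)-1α-acetoxy-1,10-dihydroparthenolide
Conditions: PPh3, DIAD, toluene, 0 °C (betaine preformed); then AcOH and 5, 0 °C to rt
Reagents that add atoms: acetic acid, CC(=O)O
Why: Mitsunobu esterification: SN2 displacement of the C1 oxyphosphonium by acetate inverts C1 from R (1β) to S (1α) and installs the acetate in the same operation; preforming the betaine keeps free phosphine away from the α-methylene lactone.

Step 4
Reactants: 6 (1S,10S)-1α-acetoxy-1,10-dihydroparthenolide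
Product: 8 (1S,4R,5R,6S,10S)-1α,13-diacetoxy-4α,5β-epoxygermacr-7(11)-en-6α,12-olide, via 13-bromo butenolide 7 (not isolated)
Conditions: NBS (1.1 equiv), AIBN (cat.), NaHCO3 (solid), PhCF3, 80 °C; then KOAc, 18-crown-6 (cat.), MeCN, rt
Reagents that add atoms: N-bromosuccinimide, O=C1CCC(=O)N1Br; potassium acetate, CC(=O)[O-].[K+]
Why: Wohl–Ziegler allylic bromination with allylic transposition, then SN2 acetate displacement: the bromine atom abstracts the only weak C–H (tertiary allylic C7–H), the allyl radical takes bromine at the primary terminus C13 to give the conjugated tetrasubstituted butenolide (the C7 stereocentre is removed), and acetate displaces the primary allylic bromide.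

Step 5
Reactants: 8 (1S,4R,5R,6S,10S)-1α,13-diacetoxy-4α,5β-epoxygermacr-7(11)-en-6α,12-olide
Product: 9 glaucolide K
Conditions: Pd(O2CCF3)2 (10 mol%), 1,2-bis(phenylsulfinyl)ethane (10 mol%), LiCl (20 mol%), 2,6-dimethyl-1,4-benzoquinone (2 equiv), methacrylic acid (5 equiv), iPr2NEt (0.5 equiv), BHT (cat.), 1,4-dioxane, 45 °C
Reagents that add atoms: methacrylic acid, C=C(C)C(=O)O
Why: Proposed new method: a vinylogous (γ′) allylic C–H acyloxylation in which a divalent palladium carboxylate/sulfoxide catalyst, bound on the open β-face of the butenolide (the H-6β side, opposite the C5 epoxide arm), removes the pseudo-axial, lactone-acidified 8β-H by carboxylate-assisted metalation to give an η3-allyl over C8–C7–C11 (the carbon-bound form of a palladium dienolate), and chloride-enforced outer-sphere attack of methacrylate at the carbonyl-remote terminus C8, anti to palladium, forms the C8–O bond as the 8α (S) ester while the quinone reoxidises zerovalent palladium; C6–H (tertiary, next to the epoxide, under the C15 methyl) and C13–H (cross-conjugated, acyloxy-deactivated) are expected to be slower; the closest known reactions are the Pd/bis-sulfoxide/quinone allylic C–H esterification of terminal alkenes and the chloride-controlled anti carboxylate attack in Pd/quinone 1,4-diacetoxylation of 1,3-dienes, neither shown at the γ′-position of a tetrasubstituted butenolide.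

## Compound list

1 | (−)-parthenolide, (4R,5R,6S,7S)-4α,5β-epoxygermacra-1(10)E,11(13)-dien-6α,12-olide | C/C1=C\CC[C@@]2(C)O[C@@H]2[C@H]2OC(=O)C(=C)[C@@H]2CC1 | starting material
2 | (11S)-13-(phenylselanyl)-11βH,13-dihydroparthenolide | C/C1=C\CC[C@@]2(C)O[C@@H]2[C@H]2OC(=O)[C@@H](C[Se]c3ccccc3)[C@@H]2CC1 | intermediate
3 | C1-alkylborane: 1β-boryl (BH2), 10αH adduct of 2 | C1C[C@H](C)[C@H]([BH2])CC[C@@]2(C)O[C@@H]2[C@H]2OC(=O)[C@@H](C[Se]c3ccccc3)[C@H]12 | intermediate
4 | selenoxide: (1R,10S)-1β-hydroxy-13-(phenylseleninyl)-1,10,11,13-tetrahydroparthenolide | C1C[C@H](C)[C@H](O)CC[C@@]2(C)O[C@@H]2[C@H]2OC(=O)[C@@H](C[Se](=O)c3ccccc3)[C@H]12 | intermediate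
5 | (1R,10S)-1β-hydroxy-1,10-dihydroparthenolide (10αH, 14β-methyl) | C1C[C@H](C)[C@H](O)CC[C@@]2(C)O[C@@H]2[C@H]2OC(=O)C(=C)[C@H]12 | intermediate
6 | (1S,10S)-1α-acetoxy-1,10-dihydroparthenolide | C1C[C@H](C)[C@@H](OC(C)=O)CC[C@@]2(C)O[C@@H]2[C@H]2OC(=O)C(=C)[C@H]12 | intermediate
7 | 13-bromo butenolide: (1S,4R,5R,6S,10S)-1α-acetoxy-13-bromo-4α,5β-epoxygermacr-7(11)-en-6α,12-olide | C1C[C@H](C)[C@@H](OC(C)=O)CC[C@@]2(C)O[C@@H]2[C@H]2OC(=O)C(CBr)=C12 | intermediate
8 | (1S,4R,5R,6S,10S)-1α,13-diacetoxy-4α,5β-epoxygermacr-7(11)-en-6α,12-olide | C1C[C@H](C)[C@@H](OC(C)=O)CC[C@@]2(C)O[C@@H]2[C@H]2OC(=O)C(COC(C)=O)=C12 | intermediate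
9 | glaucolide K, (1S,4R,5R,6S,8S,10S)-1α,13-diacetoxy-4α,5β-epoxy-8α-(methacryloyloxy)germacr-7(11)-en-6α,12-olide | C=C(C)C(=O)O[C@H]1C[C@H](C)[C@@H](OC(C)=O)CC[C@@]2(C)O[C@@H]2[C@H]2OC(=O)C(COC(C)=O)=C12 | target

## Step count and risks

Total steps: 5. Longest linear sequence: 5 steps (1 to 9).

Three steps most likely to fail:

**Step 5** (the proposed C–H methacryloxylation). Risks are site selectivity against C6–H, face selectivity at C8, and catalyst turnover on a tetrasubstituted butenolide. The fallback uses known chemistry, sets out from 8 and returns at 9. Radical allylic oxidation of the C8 methylene with tert-butyl hydroperoxide and catalytic Rh2(C6H10NO)4 (dirhodium tetracaprolactamate, divalent rhodium) in 1,2-dichloroethane at 40 °C gives the 8-oxo butenolide F1. Luche reduction (NaBH4, CeCl3·7H2O, MeOH, −78 °C) delivers hydride to the open β-face of the ketone and gives the 8α-alcohol F2. Acylation with methacrylic anhydride, Et3N and catalytic DMAP (CH2Cl2, 0 °C) gives 9. Here oxygen is installed without a stereochemical event, and C8 is set by hydride addition instead of by C–O bond formation.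

**Step 3** (Mitsunobu inversion at a hindered secondary carbinol in a ten-membered ring). Elimination and slow backside attack are the risks. The fallback sets out from 5 and returns at 6. Dess–Martin periodinane (CH2Cl2, NaHCO3) gives the 1-ketone F3. Reagent-controlled reduction with (R)-2-methyl-CBS-oxazaborolidine and catecholborane (toluene, −78 °C; catecholborane leaves the α-methylene lactone alone) gives the 1α-alcohol F4. Ac2O, pyridine and catalytic DMAP then give 6. C1 is set by catalyst-controlled hydride addition instead of SN2 inversion.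

**Step 4** (radical bromination with transposition). Bromine addition to the acrylate and HBr opening of the epoxide are the risks. The fallback sets out from 6 and returns at 8. Ionic oxyselenenylation with PhSeCl and AgOAc in AcOH/CH2Cl2 puts selenium on C11 and acetate on the β-carbon C13, giving the 11α-phenylselanyl 13-acetate F5. H2O2/pyridine (CH2Cl2, 0 °C) oxidises it to the selenoxide F6, which is not isolated and undergoes syn-elimination into C7–H, away from the acetoxy-bearing carbon, to give 8.

## Further compounds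

F1 | step 5 | 8-oxo butenolide, (1S,4R,5R,6S,10S)-1α,13-diacetoxy-4α,5β-epoxy-8-oxogermacr-7(11)-en-6α,12-olide | O=C1C[C@H](C)[C@@H](OC(C)=O)CC[C@@]2(C)O[C@@H]2[C@H]2OC(=O)C(COC(C)=O)=C12
F2 | step 5 | 8α-alcohol, (1S,4R,5R,6S,8S,10S)-1α,13-diacetoxy-4α,5β-epoxy-8α-hydroxygermacr-7(11)-en-6α,12-olide | O[C@H]1C[C@H](C)[C@@H](OC(C)=O)CC[C@@]2(C)O[C@@H]2[C@H]2OC(=O)C(COC(C)=O)=C12
F3 | step 3 | 1-ketone, (10S)-1-oxo-1,10-dihydroparthenolide | C1C[C@H](C)C(=O)CC[C@@]2(C)O[C@@H]2[C@H]2OC(=O)C(=C)[C@H]12
F4 | step 3 | 1α-alcohol, (1S,10S)-1α-hydroxy-1,10-dihydroparthenolide | C1C[C@H](C)[C@@H](O)CC[C@@]2(C)O[C@@H]2[C@H]2OC(=O)C(=C)[C@H]12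
F5 | step 4 | 11α-phenylselanyl 13-acetate, (11R)-1α,13-diacetoxy-11-(phenylselanyl)-4α,5β-epoxy-10αH-germacran-6α,12-olide | C1C[C@H](C)[C@@H](OC(C)=O)CC[C@@]2(C)O[C@@H]2[C@H]2OC(=O)[C@@](COC(C)=O)([Se]c3ccccc3)[C@H]12
F6 | step 4 | selenoxide of F5, 11α-(phenylseleninyl) analogue | C1C[C@H](C)[C@@H](OC(C)=O)CC[C@@]2(C)O[C@@H]2[C@H]2OC(=O)[C@@](COC(C)=O)([Se](=O)c3ccccc3)[C@H]12
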